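**Retrosynthetic overview**
- The quinone is made last, by oxidative demethylation of a (3S)-2'-hydroxy-3',4',5',6'-tetramethoxyisoflavan, whose only free phenol directs the oxidant to the B ring.
- That phenol comes from reductive opening of a cis-pterocarpan. The pterocarpan is closed from a cis-isoflavan-4-ol by demethylative C4–O bond formation; because the B ring is a symmetric pentamethoxyphenyl, the ring closure itself singles out the 2'-oxygen without a protecting group.
- C3, the only stereocentre, is set by asymmetric transfer hydrogenation with dynamic kinetic resolution of the isoflavone.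
- The isoflavone comes from oxidative 1,2-aryl shift and cyclisation of a 2'-hydroxychalcone, made by Claisen–Schmidt condensation of 2'-hydroxy-3',4',5'-trimethoxyacetophenone with pentamethoxybenzaldehyde.
- Ring order: pyranone ring, then the dihydrofuran ring of the pterocarpan (made, then cleaved), then the quinone.

Assumption: the stereocentre in the SMILES is C3 = S (isoflavan numbering), and the sense of induction in step 6 is assigned by the usual Noyori–Ikariya model for aryl ketones.

**Route**

Step 1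
Reactants: 1 3,4,5-trimethoxybenzaldehyde
Product: 2 2,6-dibromo-3,4,5-trimethoxybenzaldehyde
Conditions: Br2 (2.5 equiv), AcOH, 50 °C
Reagents that add atoms: bromine, BrBr
Why: Electrophilic aromatic bromination (SEAr); the only two free ring positions are each ortho/para to methoxy groups, so exhaustive bromination can only give the 2,6-dibromide.

Step 2
Reactants: 2 2,6-dibromo-3,4,5-trimethoxybenzaldehyde
Product: 3 2,3,4,5,6-pentamethoxybenzaldehyde
Conditions: NaOMe (6 equiv), CuBr (20 mol %), MeOH–DMF, 110 °C; aq. HCl work-up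
Reagents that add atoms: sodium methoxide, C[O-].[Na+]
Why: Ullmann-type Cu(I)-catalysed methoxylation of aryl bromides, helped by the ortho-formyl group, replaces both bromides and gives the symmetric pentamethoxy B-ring aldehyde.

Step 3
Reactants: 4 1,2,3,4-tetramethoxybenzene
Product: 6 2'-hydroxy-3',4',5'-trimethoxyacetophenone, via 2',3',4',5'-tetramethoxyacetophenone 5 (not isolated)
Conditions: AcCl (1.2 equiv), AlCl3 (2.5 equiv), CH2Cl2, 0 °C → reflux; aq. HCl work-up
Reagents that add atoms: acetyl chloride, CC(Cl)=O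
Why: Friedel–Crafts acylation at the only type of free position, followed by AlCl3-chelation-controlled cleavage of the methyl ether ortho to the new carbonyl (as in 1,2,3-trimethoxybenzene → 2-hydroxy-3,4-dimethoxyacetophenone), gives the chelated o-hydroxy ketone.

Step 4
Reactants: 6 2'-hydroxy-3',4',5'-trimethoxyacetophenone; 3 2,3,4,5,6-pentamethoxybenzaldehyde
Product: 7 (E)-1-(2-hydroxy-3,4,5-trimethoxyphenyl)-3-(2,3,4,5,6-pentamethoxyphenyl)prop-2-en-1-one
Conditions: KOH (50% aq.), EtOH, rt → 50 °C; then aq. HCl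
Reagents that add atoms: none
Why: Claisen–Schmidt aldol condensation of the acetophenone enolate with the non-enolisable aldehyde and E1cB dehydration gives the (E)-2'-hydroxychalcone.

Step 5
Reactants: 7 (E)-2'-hydroxychalcone
Product: 9 6,7,8-trimethoxy-3-(2,3,4,5,6-pentamethoxyphenyl)-4H-chromen-4-one, via β-keto dimethyl acetal 8 (not isolated)
Conditions: Tl(NO3)3·3H2O (1.1 equiv), MeOH–HC(OMe)3, rt; then 10% aq. HCl, MeOH, reflux
Reagents that add atoms: none
Why: Tl(III)-mediated oxidative rearrangement of a chalcone (oxythallation, then 1,2-shift of the electron-rich B ring through a phenonium ion, the chemical counterpart of isoflavone synthase) gives acetal 8, and acid closes the pyranone ring through the 2'-OH with loss of two MeOH.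

Step 6
Reactants: 9 6,7,8-trimethoxy-3-(pentamethoxyphenyl)-4H-chromen-4-one
Product: 11 (3S,4S)-6,7,8-trimethoxy-3-(2,3,4,5,6-pentamethoxyphenyl)chroman-4-ol (3,4-cis), via racemising isoflavanone 10 (not isolated)
Conditions: RuCl[(S,S)-TsDPEN](p-cymene) (2 mol %), HCO2H–Et3N (5:2), EtOAc, 40 °C
Reagents that add atoms: none
Why: Noyori–Ikariya asymmetric transfer hydrogenation with dynamic kinetic resolution; Ru–H conjugate reduction gives isoflavanone 10, C3 epimerises through the enol under Et3N, and the (S,S) catalyst reduces the (3S)-ketone fastest from the face anti to the aryl group, setting C3 (S) and C4 (S) cis.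

Step 7
Reactants: 11 (3S,4S)-cis-isoflavan-4-ol
Product: 13 (6aS,11aS)-2,3,4,7,8,9,10-heptamethoxypterocarpan (cis-fused 6a,11a-dihydro-6H-benzofuro[3,2-c]chromene), via aryl methyl oxonium bromide 12 (not isolated)
Conditions: BF3·OEt2 (1.5 equiv), n-Bu4NBr (3 equiv), CH2Cl2 (0.02 M), −40 → 0 °C
Reagents that add atoms: none
Why: Proposed new method: BF3 ionises the electron-rich benzylic C4–OH to the 2,4-dioxygenated benzyl cation (the same cation as in acid closure of 2'-hydroxyisoflavan-4-ols to pterocarpans), the oxygen of the 2'-OMe (2' and 6' are equivalent) adds to it in a 5-membered ring closure to give oxonium 12, and bromide removes the methyl group irreversibly by SN2; the closest known reaction types are MeO-5 neighbouring-group participation in solvolysis and demethylative halocyclisation of o-anisyl alkynes to benzofurans and chromones; the cis ring fusion is enforced by the 6,5-bicycle and C3 is untouched as long as E1 loss of H3 is outrun (low temperature, high bromide concentration, no base).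

Step 8
Reactants: 13 (6aS,11aS)-heptamethoxypterocarpan
Product: 14 2,3,4,5-tetramethoxy-6-[(3S)-6,7,8-trimethoxychroman-3-yl]phenol
Conditions: H2 (1 atm), 10% Pd/C, AcOH, rt
Reagents that add atoms: none
Why: Pd-catalysed hydrogenolysis of the benzylic aryl ether C11a–O bond (the classical pterocarpan → 2'-hydroxyisoflavan cleavage, the chemical counterpart of pterocarpan reductase) removes the C4 oxygen and frees the 2'-phenol without touching C3.

Step 9
Reactants: 14 (3S)-2'-hydroxy-3',4',5',6'-tetramethoxyisoflavan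
Product: 15 2,3,5-trimethoxy-6-[(3S)-6,7,8-trimethoxychroman-3-yl]cyclohexa-2,5-diene-1,4-dione (target)
Conditions: PhI(OAc)2 (1.1 equiv), MeCN–H2O (2:1), 0 °C
Reagents that add atoms: water, O
Why: Hypervalent-iodine oxidative demethylation of a p-methoxyphenol; ligand exchange at the only free phenol, attack of water at the para carbon and loss of MeOH give the p-quinone, while the fully etherified A ring and the C3 stereocentre are not touched.

**Compound list**
1 | 3,4,5-trimethoxybenzaldehyde | COc1cc(C=O)cc(OC)c1OC | starting material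
2 | 2,6-dibromo-3,4,5-trimethoxybenzaldehyde | COc1c(Br)c(C=O)c(Br)c(OC)c1OC | intermediate
3 | 2,3,4,5,6-pentamethoxybenzaldehyde | COc1c(OC)c(OC)c(C=O)c(OC)c1OC | intermediate
4 | 1,2,3,4-tetramethoxybenzene | COc1ccc(OC)c(OC)c1OC | starting material
5 | 2',3',4',5'-tetramethoxyacetophenone | CC(=O)c1cc(OC)c(OC)c(OC)c1OC | intermediate (not isolated)
6 | 2'-hydroxy-3',4',5'-trimethoxyacetophenone | CC(=O)c1cc(OC)c(OC)c(OC)c1O | intermediate
7 | (E)-1-(2-hydroxy-3,4,5-trimethoxyphenyl)-3-(2,3,4,5,6-pentamethoxyphenyl)prop-2-en-1-one | COc1cc(C(=O)/C=C/c2c(OC)c(OC)c(OC)c(OC)c2OC)c(O)c(OC)c1OC | intermediate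
8 | 1-(2-hydroxy-3,4,5-trimethoxyphenyl)-3,3-dimethoxy-2-(2,3,4,5,6-pentamethoxyphenyl)propan-1-one (racemic) | COC(OC)C(C(=O)c1cc(OC)c(OC)c(OC)c1O)c1c(OC)c(OC)c(OC)c(OC)c1OC | intermediate (not isolated)
9 | 6,7,8-trimethoxy-3-(2,3,4,5,6-pentamethoxyphenyl)-4H-chromen-4-one | COc1cc2c(=O)c(-c3c(OC)c(OC)c(OC)c(OC)c3OC)coc2c(OC)c1OC | intermediate
10 | 6,7,8-trimethoxy-3-(2,3,4,5,6-pentamethoxyphenyl)chroman-4-one (racemic, C3 epimerising) | COc1cc2C(=O)C(c3c(OC)c(OC)c(OC)c(OC)c3OC)COc2c(OC)c1OC | intermediate (not isolated)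
11 | (3S,4S)-6,7,8-trimethoxy-3-(2,3,4,5,6-pentamethoxyphenyl)chroman-4-ol (cis) | COc1cc2[C@@H](O)[C@@H](c3c(OC)c(OC)c(OC)c(OC)c3OC)COc2c(OC)c1OC | intermediate
12 | (6aS,11aS)-2,3,4,7,8,9,10-heptamethoxy-11-methyl-6a,11a-dihydro-6H-benzofuro[3,2-c]chromen-11-ium bromide | COc1cc2[C@H]3[O+](C)c4c(OC)c(OC)c(OC)c(OC)c4[C@H]3COc2c(OC)c1OC.[Br-] | intermediate (not isolated)
13 | (6aS,11aS)-2,3,4,7,8,9,10-heptamethoxy-6a,11a-dihydro-6H-benzofuro[3,2-c]chromene (cis-pterocarpan) | COc1cc2[C@H]3Oc4c(OC)c(OC)c(OC)c(OC)c4[C@H]3COc2c(OC)c1OC | intermediate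
14 | 2,3,4,5-tetramethoxy-6-[(3S)-6,7,8-trimethoxychroman-3-yl]phenol | COc1c(OC)c(OC)c(O)c([C@H]2COc3c(cc(OC)c(OC)c3OC)C2)c1OC | intermediate
15 | 2,3,5-trimethoxy-6-[(3S)-6,7,8-trimethoxychroman-3-yl]cyclohexa-2,5-diene-1,4-dione | COC1=C(OC)C(=O)C([C@H]2COc3c(cc(OC)c(OC)c3OC)C2)=C(OC)C1=O | target

**Step count**
Total: 9 steps. Longest linear sequence: 8 steps (steps 1, 2, 4, 5, 6, 7, 8, 9 from compound 1).

**Three steps most likely to fail**

Step 7 (demethylative pterocarpan closure). The C4 cation may lose H3 to give the isoflav-3-ene before the oxonium is demethylated, which would lower the yield or erode the ee at C3. The ee of 13 must therefore be checked against 11. The fallback sets out from 3 and comes back at 14; it singles out the 2'-oxygen before the rings are built instead of by the ring closure. BCl3 (CH2Cl2, −78 → 0 °C) cleaves one of the two equivalent methyl ethers ortho to the formyl group of 3 to give 2-hydroxy-3,4,5,6-tetramethoxybenzaldehyde F1, and BnBr/K2CO3 in DMF gives 2-(benzyloxy)-3,4,5,6-tetramethoxybenzaldehyde F2. Condensation with 6 as in step 4 gives benzyloxy chalcone F3. Tl(NO3)3/MeOH then HCl as in step 5 gives benzyloxy isoflavone F5 through dimethyl acetal F4. The transfer hydrogenation of step 6 gives (3S,4S)-benzyloxy isoflavan-4-ol F7 through isoflavanone F6. H2 with Pd/C in AcOH then removes the benzyl group to give 2'-hydroxy isoflavan-4-ol F8, which closes to 13 under the acid and is hydrogenolysed on to 14 in the same flask.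

Step 5 (oxidative aryl shift). The migrating aryl group is fully substituted with two ortho methoxy groups, and the A ring is a chelated p-methoxyphenol that Tl(III) could oxidise instead of the alkene. The fallback sets out from 7 and comes back at 9; it closes the ring first and shifts the aryl group second, so that no free phenol meets the oxidant. NaOAc in refluxing EtOH (6-endo oxa-Michael addition, the chalcone isomerase reaction) gives racemic 6,7,8-trimethoxy-2-(pentamethoxyphenyl)chroman-4-one F9. PhI(OH)OTs in refluxing MeCN then attacks the enol at C3, the aryl group shifts from C2 to C3, and loss of a proton gives 9.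

Step 2 (double methoxylation next to a free aldehyde). Hydrodebromination or attack on the formyl group under hot methoxide may dominate. The fallback sets out from 4 and comes back at 3; it builds the pentamethoxy ring by directed metalation with no halide displacement. n-BuLi/TMEDA (THF, 0 °C) lithiates 4 at C5 and B(OMe)3 gives dimethyl (2,3,4,5-tetramethoxyphenyl)boronate F10 (not isolated), which H2O2/NaOH oxidises to 2,3,4,5-tetramethoxyphenol F11. MeI/K2CO3 in acetone gives pentamethoxybenzene F12, and a second ortho-lithiation (n-BuLi/TMEDA, THF, 0 °C) followed by DMF gives 3.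

**Further compounds**
F1 | step 7 | 2-hydroxy-3,4,5,6-tetramethoxybenzaldehyde | COc1c(OC)c(OC)c(C=O)c(O)c1OC
F2 | step 7 | 2-(benzyloxy)-3,4,5,6-tetramethoxybenzaldehyde | COc1c(OC)c(OC)c(C=O)c(OCc2ccccc2)c1OC
F3 | step 7 | (E)-3-[2-(benzyloxy)-3,4,5,6-tetramethoxyphenyl]-1-(2-hydroxy-3,4,5-trimethoxyphenyl)prop-2-en-1-one | COc1cc(C(=O)/C=C/c2c(OCc3ccccc3)c(OC)c(OC)c(OC)c2OC)c(O)c(OC)c1OC
F4 | step 7 | 2-[2-(benzyloxy)-3,4,5,6-tetramethoxyphenyl]-1-(2-hydroxy-3,4,5-trimethoxyphenyl)-3,3-dimethoxypropan-1-one (racemic) | COC(OC)C(C(=O)c1cc(OC)c(OC)c(OC)c1O)c1c(OCc2ccccc2)c(OC)c(OC)c(OC)c1OC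
F5 | step 7 | 3-[2-(benzyloxy)-3,4,5,6-tetramethoxyphenyl]-6,7,8-trimethoxy-4H-chromen-4-one | COc1cc2c(=O)c(-c3c(OCc4ccccc4)c(OC)c(OC)c(OC)c3OC)coc2c(OC)c1OC
F6 | step 7 | 3-[2-(benzyloxy)-3,4,5,6-tetramethoxyphenyl]-6,7,8-trimethoxychroman-4-one (racemic) | COc1cc2C(=O)C(c3c(OCc4ccccc4)c(OC)c(OC)c(OC)c3OC)COc2c(OC)c1OC
F7 | step 7 | (3S,4S)-3-[2-(benzyloxy)-3,4,5,6-tetramethoxyphenyl]-6,7,8-trimethoxychroman-4-ol | COc1cc2[C@@H](O)[C@@H](c3c(OCc4ccccc4)c(OC)c(OC)c(OC)c3OC)COc2c(OC)c1OC
F8 | step 7 | (3S,4S)-3-(2-hydroxy-3,4,5,6-tetramethoxyphenyl)-6,7,8-trimethoxychroman-4-ol | COc1cc2[C@@H](O)[C@@H](c3c(O)c(OC)c(OC)c(OC)c3OC)COc2c(OC)c1OC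
F9 | step 5 | 6,7,8-trimethoxy-2-(2,3,4,5,6-pentamethoxyphenyl)chroman-4-one (racemic) | COc1cc2C(=O)CC(c3c(OC)c(OC)c(OC)c(OC)c3OC)Oc2c(OC)c1OC
F10 | step 2 | dimethyl (2,3,4,5-tetramethoxyphenyl)boronate | COB(OC)c1cc(OC)c(OC)c(OC)c1OC
F11 | step 2 | 2,3,4,5-tetramethoxyphenol | COc1cc(O)c(OC)c(OC)c1OC
F12 | step 2 | pentamethoxybenzene | COc1cc(OC)c(OC)c(OC)c1OC
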